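## Retrosynthetic overview

1. Gnetofuran A ⇒ E‑selective Wittig reaction between the (2R,3S)‑5‑formyl phenylcoumaran and a 3,5‑dihydroxybenzyl phosphonium salt (stilbene C=C made last).
2. The phenylcoumaran ⇒ an achiral 2,3‑diarylallyl alcohol by disconnection of the O1–C2 bond. A catalytic enantioselective 5‑ring hydroaryloxylation closes the dihydrofuran ring and sets C2 and C3 in one C–O bond‑forming step.
3. The diarylallyl alcohol ⇒ 5‑iodovanillin + a 2‑boryl cinnamyl alcohol (Suzuki). The boronate comes from an aryl propargyl alcohol (Cu–B syn‑protoboration), itself from 4‑iodo‑2‑methoxyphenol + propargyl alcohol (Sonogashira).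
4. Ring order: the three benzene rings are bought; the dihydrofuran ring is the only ring formed (step 3).

The enantiomer of the acid catalyst in step 3 is chosen to give the (2R,3S) product.

## Route

Step 1
Reactants: 1 (4‑iodo‑2‑methoxyphenol); 2 (propargyl alcohol)
Product: 3 3‑(4‑hydroxy‑3‑methoxyphenyl)prop‑2‑yn‑1‑ol
Conditions: PdCl2(PPh3)2 (2 mol%), CuI (4 mol%), Et3N, THF, 45 °C
Reagents that add atoms: none
Why: Sonogashira coupling; an aryl iodide couples readily with propargyl alcohol even with the free para‑phenol, and no stereocentre is involved.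

Step 2
Reactants: 3 (3‑(4‑hydroxy‑3‑methoxyphenyl)prop‑2‑yn‑1‑ol); 4 (5‑iodovanillin, 4‑hydroxy‑3‑iodo‑5‑methoxybenzaldehyde)
Product: 6 4‑hydroxy‑3‑[(1Z)‑3‑hydroxy‑1‑(4‑hydroxy‑3‑methoxyphenyl)prop‑1‑en‑2‑yl]‑5‑methoxybenzaldehyde, via alkenyl pinacolboronate 5 (not isolated)
Conditions: CuCl (5 mol%), Xantphos (5 mol%), NaOtBu (20 mol%), B2pin2 (1.15 equiv), MeOH (2 equiv), THF, rt; then 4 (0.9 equiv), Pd(dppf)Cl2 (3 mol%), 2 M aq K3PO4, 60 °C
Reagents that add atoms: bis(pinacolato)diboron, CC1(C)OB(OC1(C)C)B1OC(C)(C)C(C)(C)O1 (gives the Bpin group of intermediate 5; no atom of it remains in 6)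
Why: Cu‑catalysed syn‑protoboration of an aryl alkyne puts boron on the carbon remote from the arene with H and B cis, and the crude alkenyl‑Bpin then undergoes Suzuki–Miyaura coupling with retention at the o‑iodophenol of 5‑iodovanillin, fixing the Z‑alkene (aryl rings trans); no stereocentre.

Step 3
Reactants: 6 (4‑hydroxy‑3‑[(1Z)‑3‑hydroxy‑1‑(4‑hydroxy‑3‑methoxyphenyl)prop‑1‑en‑2‑yl]‑5‑methoxybenzaldehyde)
Product: 7 (2R,3S)‑2‑(4‑hydroxy‑3‑methoxyphenyl)‑3‑(hydroxymethyl)‑7‑methoxy‑2,3‑dihydro‑1‑benzofuran‑5‑carbaldehyde (trans)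
Conditions: 3,3'‑bis(2,4,6‑triisopropylphenyl)‑BINOL N‑triflylphosphoramide (5 mol%, of the handedness that delivers the (2R,3S) product), CHCl3 (0.02 M), 5 Å MS, −20 °C → rt
Reagents that add atoms: none
Why: Proposed new method: a chiral Brønsted‑acid‑catalysed, redox‑neutral 5‑ring hydroaryloxylation (cycloisomerisation) of a vinylogous phenol‑enol, in which the confined acid hydrogen‑bonds the acidic vanillin‑type OH and relays its proton to the fully substituted alkene carbon while that oxygen closes on the carbon para‑conjugated to the guaiacyl OH (asynchronous syn‑addition through a p‑quinone‑methide‑like contact ion pair), so that one face‑selective event forms the O1–C2 bond and sets C3 (proton delivery) and C2 (C–O closure) as the trans‑(2R,3S) isomer (syn‑addition to the Z‑alkene and the thermodynamic preference both give trans), the formyl group (para to the closing OH, meta to the alkene) deactivating the central ring against protonation at the other alkene carbon; the closest known reaction types are confined‑acid (imidodiphosphorimidate) asymmetric intramolecular hydroalkoxylation of alkenes, chiral phosphoric acid 1,6‑additions to in situ p‑quinone methides, acid activation of o‑hydroxystyrenes, and the biosynthetic quinone‑methide closure of phenylcoumarans.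

Step 4
Reactants: 8 (3,5‑dihydroxybenzyl alcohol)
Product: 9 tributyl(3,5‑dihydroxybenzyl)phosphonium bromide
Conditions: Bu3P (1.1 equiv), 48% aq HBr (1.1 equiv), MeCN, 0 °C → reflux
Reagents that add atoms: tributylphosphine, CCCCP(CCCC)CCCC; hydrogen bromide, Br
Why: Direct conversion of a benzylic alcohol to a phosphonium salt with a phosphine hydrobromide (benzylic bromide formed in situ, then SN2 by the phosphine); the phenols are inert under these conditions and no stereocentre is involved.

Step 5
Reactants: 7 ((2R,3S)‑2‑(4‑hydroxy‑3‑methoxyphenyl)‑3‑(hydroxymethyl)‑7‑methoxy‑2,3‑dihydro‑1‑benzofuran‑5‑carbaldehyde); 9 (tributyl(3,5‑dihydroxybenzyl)phosphonium bromide)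
Product: 11 gnetofuran A, 5‑[(E)‑2‑[(2R,3S)‑2‑(4‑hydroxy‑3‑methoxyphenyl)‑3‑(hydroxymethyl)‑7‑methoxy‑2,3‑dihydro‑1‑benzofuran‑5‑yl]ethenyl]benzene‑1,3‑diol, via tributylphosphonium ylide 10 (not isolated)
Conditions: 9 (1.8 equiv), KHMDS (7.5 equiv), THF/DMPU, −78 °C; then 7, −78 → 0 °C; aq NH4Cl
Reagents that add atoms: none
Why: Wittig olefination with a semi‑stabilised benzylic trialkylphosphonium ylide, which is intrinsically E‑selective, run cold with all OH groups as potassium salts so that the aryl aldehyde is consumed before the phenoxide of 7 can open the ring; C2 and C3 are not touched.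

## Compound list

1 | 4‑iodo‑2‑methoxyphenol | COc1cc(I)ccc1O | starting material
2 | propargyl alcohol | C#CCO | starting material
3 | 3‑(4‑hydroxy‑3‑methoxyphenyl)prop‑2‑yn‑1‑ol | COc1cc(C#CCO)ccc1O | intermediate
4 | 5‑iodovanillin (4‑hydroxy‑3‑iodo‑5‑methoxybenzaldehyde) | COc1cc(C=O)cc(I)c1O | starting material
5 | (2Z)‑3‑(4‑hydroxy‑3‑methoxyphenyl)‑2‑(4,4,5,5‑tetramethyl‑1,3,2‑dioxaborolan‑2‑yl)prop‑2‑en‑1‑ol (not isolated) | COc1cc(/C=C(\CO)B2OC(C)(C)C(C)(C)O2)ccc1O | intermediate
6 | 4‑hydroxy‑3‑[(1Z)‑3‑hydroxy‑1‑(4‑hydroxy‑3‑methoxyphenyl)prop‑1‑en‑2‑yl]‑5‑methoxybenzaldehyde | COc1cc(/C=C(\CO)c2cc(C=O)cc(OC)c2O)ccc1O | intermediate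
7 | (2R,3S)‑2‑(4‑hydroxy‑3‑methoxyphenyl)‑3‑(hydroxymethyl)‑7‑methoxy‑2,3‑dihydro‑1‑benzofuran‑5‑carbaldehyde | COc1cc([C@@H]2Oc3c(OC)cc(C=O)cc3[C@H]2CO)ccc1O | intermediate
8 | 3,5‑dihydroxybenzyl alcohol | OCc1cc(O)cc(O)c1 | starting material
9 | tributyl(3,5‑dihydroxybenzyl)phosphonium bromide | CCCC[P+](CCCC)(CCCC)Cc1cc(O)cc(O)c1.[Br-] | intermediate
10 | tributyl(3,5‑dihydroxybenzylidene)phosphorane (not isolated; drawn neutral, present as its dipotassium bis‑phenoxide) | CCCCP(CCCC)(CCCC)=Cc1cc(O)cc(O)c1 | intermediate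
11 | gnetofuran A | COc1cc([C@@H]2Oc3c(OC)cc(/C=C/c4cc(O)cc(O)c4)cc3[C@H]2CO)ccc1O | target

## Step count and risks

Total step count: 5. Longest linear sequence: 4 (steps 1, 2, 3, 5); step 4 is a one‑step side branch.

The three steps most likely to fail:

**Step 3 (the proposed new step).** It may fail through low reactivity or low ee. It may also fail through protonation at the other alkene carbon (o‑quinone‑methide channel, draining to the 2,3‑diarylpropanal) or through acid ionisation of the allylic alcohol (leading to a 3‑benzylbenzofuran). The fallback uses only known reaction types, sets out from 6 and returns to 7. Iridium‑catalysed asymmetric hydrogenation of the trisubstituted allylic alcohol ([Ir(cod)(PHOX)]BArF of the appropriate hand, H2 50 bar, CH2Cl2, rt) gives 4‑hydroxy‑3‑[(2S)‑1‑hydroxy‑3‑(4‑hydroxy‑3‑methoxyphenyl)propan‑2‑yl]‑5‑methoxybenzaldehyde F1. DDQ (1.05 equiv, dioxane, rt) then oxidises the 4‑hydroxybenzylic CH2 to the p‑quinone methide, which the neighbouring phenol traps. This is the same oxidative C–O closure as the 2'‑hydroxyisoflavan to pterocarpan reaction; the existing C3 centre directs the closure trans, giving 7.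

**Step 5.** The polyanionic ylide may be poorly soluble or sluggish, the E/Z ratio may be lower than expected, and the phenoxide of 7 can expel the p‑formylphenoxide (ring opening to a quinone methide) if the mixture warms before the aldehyde is consumed. The fallback sets out from 7 and returns to 11. A fast methylenation (Ph3PCH3Br, KOtBu, THF, −78 → 0 °C) gives [(2R,3S)‑5‑ethenyl‑2‑(4‑hydroxy‑3‑methoxyphenyl)‑7‑methoxy‑2,3‑dihydro‑1‑benzofuran‑3‑yl]methanol F2. A Mizoroki–Heck reaction of this styrene with commercial 5‑iodoresorcinol (Pd(OAc)2, P(o‑tol)3, Et3N, DMF, 90 °C), in which no phenoxide is generated, builds the E‑stilbene and gives 11 directly.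

**Step 2.** The regiochemistry of the Cu–B addition may be eroded by the electron‑rich phenol‑bearing arene and the propargylic OH, and residual copper may slow the one‑pot Suzuki coupling. The fallback sets out from 3 and returns to 6. Pd‑catalysed hydrostannation (Bu3SnH, PdCl2(PPh3)2, THF, 0 °C), whose regiochemistry is controlled by the propargylic OH and the electron‑rich arene and puts tin on the carbinol‑proximal carbon by syn‑addition, gives (2E)‑3‑(4‑hydroxy‑3‑methoxyphenyl)‑2‑(tributylstannyl)prop‑2‑en‑1‑ol F3. Stille coupling of this stannane with 4 (Pd(PPh3)4, CuI, DMF, 60 °C) gives 6 with the same alkene geometry.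

Further compounds

F1 | step 3 | 4‑hydroxy‑3‑[(2S)‑1‑hydroxy‑3‑(4‑hydroxy‑3‑methoxyphenyl)propan‑2‑yl]‑5‑methoxybenzaldehyde | OC[C@@H](Cc1ccc(O)c(OC)c1)c1cc(C=O)cc(OC)c1O
F2 | step 5 | [(2R,3S)‑5‑ethenyl‑2‑(4‑hydroxy‑3‑methoxyphenyl)‑7‑methoxy‑2,3‑dihydro‑1‑benzofuran‑3‑yl]methanol | COc1cc([C@@H]2Oc3c(OC)cc(C=C)cc3[C@H]2CO)ccc1O
F3 | step 2 | (2E)‑3‑(4‑hydroxy‑3‑methoxyphenyl)‑2‑(tributylstannyl)prop‑2‑en‑1‑ol | COc1cc(/C=C(\CO)[Sn](CCCC)(CCCC)CCCC)ccc1O
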